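**Strategy.** Everything rests on cutting the butenolide ring (O, C15, C14, C13, C16; labdane numbering) at C13–C16 and O–C15, so that the lactone carboxyl is CO2. The precursor is a (12E)-13-iodoalkene whose 14,15-diol is masked as a cyclic methyl orthoacetate. In one pot, I/Li exchange and carboxylation forge C13–C16; acid then converts the orthoester into a dioxolan-2-ylium ion that the new carboxylate opens at primary C15. The step exploits the vicinal C14–O/C15–O pair of the γ-lactone: ring closure and placement of the acetate on O14 are one event. The ent-labdane decalin comes from an auxiliary-controlled Mn(III)/Cu(II) radical bicyclization.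

Key step: step 12

Remarks on the chemistry:
- Atom labels follow labdane numbering of the target: decalin C1–C10, chain C11–C12, lactone C13–C16 (C16 = carbonyl), C17 = exocyclic CH2, C18 = methyl and C19 = CH2OH on C4, C20 = methyl on C10.
- Assumption: in step 7 the (1S,2R,5S)-8-phenylmenthyl ester is taken to direct C4–C5 bond formation to the face that gives the ent-labdane series. Should the opposite sense be found, the (1R,2S,5R) antipode of the auxiliary is used and nothing else changes.
- Compounds 1, 3, 8 and 9 are purchased.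

Step 1
Reactants: 1 (R)-2,2-dimethyl-1,3-dioxolane-4-carbaldehyde
Product: 2 (S)-4-ethynyl-2,2-dimethyl-1,3-dioxolane
Conditions: Ohira–Bestmann reagent, K2CO3, MeOH, 0 °C to rt
Reagents that add atoms: dimethyl (1-diazo-2-oxopropyl)phosphonate, CC(=O)C(=[N+]=[N-])P(=O)(OC)OC
Why: Seyferth–Gilbert homologation in its Ohira–Bestmann form turns the aldehyde into the terminal alkyne under mild base, the C14 stereocentre being carried over unchanged from the chiral pool.

Step 2
Reactants: 2 (S)-4-ethynyl-2,2-dimethyl-1,3-dioxolane; 3 geranyl bromide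
Product: 5 (4S)-4-[(4E)-5,9-dimethyldeca-4,8-dien-1-yn-1-yl]-2,2-dimethyl-1,3-dioxolane, via alkynylmagnesium bromide 4 (not isolated)
Conditions: EtMgBr, THF, 0 °C to rt; CuBr·SMe2 (10 mol %), then 3, rt to 45 °C
Reagents that add atoms: none
Why: Copper-catalysed coupling of an alkynyl Grignard reagent with a primary allylic bromide should give the skipped enyne by direct (SN2) substitution with the E-olefin intact.

Step 3
Reactants: 5 skipped enyne
Product: 6 (2E,6E)-10-[(4S)-2,2-dimethyl-1,3-dioxolan-4-yl]-2,6-dimethyldeca-2,6-dien-9-yn-1-ol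
Conditions: SeO2 (cat.), t-BuOOH, salicylic acid (cat.), CH2Cl2, 0 °C to rt; then NaBH4, MeOH (returns any enal to 6)
Reagents that add atoms: selenium dioxide, O=[Se]=O; tert-butyl hydroperoxide, CC(C)(C)OO
Why: SeO2 allylic oxidation (ene reaction then [2,3]-shift) attacks the most electron-rich, terminal trisubstituted olefin at its E-methyl group, which fixes the E geometry of the new allylic alcohol.

Step 4
Reactants: 6 allylic alcohol
Product: 7 (4S)-4-[(4E,8E)-10-bromo-5,9-dimethyldeca-4,8-dien-1-yn-1-yl]-2,2-dimethyl-1,3-dioxolane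
Conditions: CBr4, PPh3, CH2Cl2, 0 °C
Reagents that add atoms: carbon tetrabromide, BrC(Br)(Br)Br
Why: The Appel reaction converts the primary allylic alcohol into the bromide under neutral conditions that spare the acetonide and the olefin geometry.

Step 5
Reactants: 8 (1S,2R,5S)-8-phenylmenthol; 9 ethyl 2-methyl-3-oxobutanoate
Product: 10 (1S,2R,5S)-8-phenylmenthyl 2-methyl-3-oxobutanoate (both C2 epimers)
Conditions: DMAP (cat.), toluene, reflux with removal of EtOH
Reagents that add atoms: none
Why: DMAP-catalysed transesterification of a β-keto ester (acylketene pathway) loads the hindered auxiliary; the C2 configuration is irrelevant because C2 becomes a radical centre later.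

Step 6
Reactants: 10 auxiliary keto ester; 7 allylic bromide
Product: 12 (1S,2R,5S)-8-phenylmenthyl (6E,10E)-14-[(4S)-2,2-dimethyl-1,3-dioxolan-4-yl]-2,6,10-trimethyl-3-oxotetradeca-6,10-dien-13-ynoate, via dilithio dianion 11 (not isolated)
Conditions: LDA (2.1 equiv), THF, −78 to 0 °C; then 7, −78 to 0 °C; AcOH quench
Reagents that add atoms: none
Why: γ-Alkylation of a β-keto ester dianion by a primary allylic bromide is fast and site-selective, giving the all-E cyclisation substrate.

Step 7
Reactants: 12 polyene keto ester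
Product: 13 decalin keto ester [3-oxo; C19 ester axial and syn to C20; H5 anti to C20; C9 side chain equatorial; exocyclic C8=C17; side chain CH2–C≡C–(4S)-dioxolanyl]
Conditions: Mn(OAc)3·2H2O (2.2 equiv), Cu(OAc)2·H2O (1 equiv), degassed AcOH, 25–40 °C
Reagents that add atoms: none
Why: Mn(III)-based oxidative radical bicyclisation (6-endo, 6-endo) through a chair–chair array sets C4, C5, C10 and C9 relative to one another (trans-decalin, axial ester, equatorial side chain), the phenylmenthyl group selects the radical face and hence the absolute series, and Cu(II) oxidises the tertiary C8 radical to the exocyclic olefin.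

Step 8
Reactants: 13 decalin keto ester
Product: 14 3,19-diol [3-OH equatorial and cis to the axial C19 CH2OH]
Conditions: LiAlH4, THF, 0 °C to rt; aqueous NaOH work-up
Reagents that add atoms: none
Why: Hydride reduction of the ketone by axial attack, away from the axial C4 substituent, should give the equatorial C3 alcohol, and the same reagent reduces the neopentyl ester to C19–OH with release of the auxiliary.

Step 9
Reactants: 14 3,19-diol
Product: 15 3,19-O-(di-tert-butylsilylene) derivative of 14
Conditions: t-Bu2Si(OTf)2, 2,6-lutidine, CH2Cl2, 0 °C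
Reagents that add atoms: di-tert-butylsilyl bis(trifluoromethanesulfonate), CC(C)(C)[Si](OS(=O)(=O)C(F)(F)F)(OS(=O)(=O)C(F)(F)F)C(C)(C)C
Why: Silylene formation on the 1,3-diol gives a six-membered protecting ring that resists mild acid and organolithiums and leaves by fluoride at the end.

Step 10
Reactants: 15 silylene alkyne
Product: 17 (12E)-13-iodoalkene [I on C13, H12 cis to I; dioxolane on C13], via vinylstannane 16 (not isolated)
Conditions: Bu3SnH, PdCl2(PPh3)2 (3 mol %), THF, 0 °C to rt; then I2, CH2Cl2, 0 °C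
Reagents that add atoms: tributyltin hydride, CCCC[SnH](CCCC)CCCC; iodine, II
Why: Palladium-catalysed syn-hydrostannation places tin on the alkyne carbon next to the oxygenated C14 and hydrogen on C12, and iododestannylation with retention fixes the 12E geometry; the minor regioisomer is removed by chromatography.

Step 11
Reactants: 17 iodoalkene acetonide
Product: 19 14,15-cyclic methyl orthoacetate of the iodoalkene (both epimers at the orthoester carbon), via iodo diol 18 (not isolated)
Conditions: PPTS, MeOH, 45 °C; evaporate; MeC(OMe)3, PPTS (cat.), CH2Cl2, rt; Et3N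
Reagents that add atoms: trimethyl orthoacetate, COC(C)(OC)OC
Why: Acetal methanolysis frees the terminal 1,2-diol while the silylene survives, and orthoester exchange then closes the 2-methoxy-2-methyl-1,3-dioxolane, whose new centre is lost in the next step.

Step 12
Reactants: 19 iodoalkene orthoacetate
Product: 22 3,19-O-(di-tert-butylsilylene)-14-O-acetylandrographolide, via vinyllithium 20 (not isolated), via lithium carboxylate 21 (not isolated)
Conditions: t-BuLi (2.1 equiv), THF, −78 °C; dry CO2, −78 °C; Ar purge; (±)-camphorsulfonic acid (1.1 equiv), 5 Å MS, −78 to 40 °C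
Reagents that add atoms: carbon dioxide, O=C=O
Why: Iodine–lithium exchange with retention of olefin geometry gives the 13-lithio species, which adds to CO2 to form C13–C16. Protonation then lets the acid ionise the neighbouring orthoester (loss of MeOH) to a 2-methyl-1,3-dioxolan-2-ylium ion, and the carboxylate opens this ion by SN2 attack at C15, forming O–C15 and leaving the former O15 as the carbonyl oxygen of the acetate on O14. The closest known reaction types are the Prévost-type opening of acyloxonium ions by carboxylates at carbon, the O-alkylation of carboxylic acids by orthoesters, and vinyllithium carboxylation. The γ-lactone closes in the 5-exo-tet mode. No stereocentre is created: the C14–O bond is never broken, and the E-olefin follows from the retentive Sn→I→Li→C sequence. The step needs C15 rather than C14 to be attacked, which the primary carbon and the five- versus four-membered ring secure, and it needs carboxylation to outrun β-elimination of the lithio species, which −78 °C and immediate CO2 addition secure.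

Step 13
Reactants: 22 silylene-protected 14-acetate
Product: 23 14-O-acetylandrographolide (target)
Conditions: HF·pyridine, pyridine, THF, 0 °C to rt
Reagents that add atoms: none
Why: Fluoride-mediated desilylation under buffered acidic conditions removes the silylene without touching the allylic acetate, the lactone or the exocyclic olefin.

**Compound list**

1 | (R)-2,2-dimethyl-1,3-dioxolane-4-carbaldehyde | O=C[C@H]1COC(C)(C)O1 | starting material
2 | (S)-4-ethynyl-2,2-dimethyl-1,3-dioxolane | C#C[C@H]1COC(C)(C)O1 | intermediate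
3 | geranyl bromide, (2E)-1-bromo-3,7-dimethylocta-2,6-diene | CC(C)=CCC/C(C)=C/CBr | starting material
4 | alkynylmagnesium bromide of 2 | Br[Mg]C#C[C@H]1COC(C)(C)O1 | intermediate (not isolated)
5 | (4S)-4-[(4E)-5,9-dimethyldeca-4,8-dien-1-yn-1-yl]-2,2-dimethyl-1,3-dioxolane | CC(C)=CCC/C(C)=C/CC#C[C@H]1COC(C)(C)O1 | intermediate
6 | (2E,6E)-10-[(4S)-2,2-dimethyl-1,3-dioxolan-4-yl]-2,6-dimethyldeca-2,6-dien-9-yn-1-ol | OC/C(C)=C/CC/C(C)=C/CC#C[C@H]1COC(C)(C)O1 | intermediate
7 | (4S)-4-[(4E,8E)-10-bromo-5,9-dimethyldeca-4,8-dien-1-yn-1-yl]-2,2-dimethyl-1,3-dioxolane | BrC/C(C)=C/CC/C(C)=C/CC#C[C@H]1COC(C)(C)O1 | intermediate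
8 | (1S,2R,5S)-5-methyl-2-(2-phenylpropan-2-yl)cyclohexan-1-ol, (+)-8-phenylmenthol | CC(C)(c1ccccc1)[C@H]1CC[C@H](C)C[C@@H]1O | starting material
9 | ethyl 2-methyl-3-oxobutanoate | CCOC(=O)C(C)C(C)=O | starting material
10 | (1S,2R,5S)-8-phenylmenthyl 2-methyl-3-oxobutanoate (C2 epimers) | CC(=O)C(C)C(=O)O[C@H]1C[C@@H](C)CC[C@@H]1C(C)(C)c1ccccc1 | intermediate
11 | dilithio dianion of 10 (γ-carbanion, enolate) | [Li]CC(O[Li])=C(C)C(=O)O[C@H]1C[C@@H](C)CC[C@@H]1C(C)(C)c1ccccc1 | intermediate (not isolated)
12 | (1S,2R,5S)-8-phenylmenthyl (6E,10E)-14-[(4S)-2,2-dimethyl-1,3-dioxolan-4-yl]-2,6,10-trimethyl-3-oxotetradeca-6,10-dien-13-ynoate (C2 epimers) | CC(C(=O)CC/C(C)=C/CC/C(C)=C/CC#C[C@H]1COC(C)(C)O1)C(=O)O[C@H]1C[C@@H](C)CC[C@@H]1C(C)(C)c1ccccc1 | intermediate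
13 | decalin keto ester: 3-oxo, axial C19 8-phenylmenthyl ester syn to C20, trans ring fusion, exocyclic C8=C17, equatorial C9–CH2–C≡C–(4S)-dioxolanyl | C=C1CC[C@@H]2[C@](C)(C(=O)O[C@H]3C[C@@H](C)CC[C@@H]3C(C)(C)c3ccccc3)C(=O)CC[C@@]2(C)[C@@H]1CC#C[C@H]1COC(C)(C)O1 | intermediate
14 | 3,19-diol of the decalin alkyne (3-OH equatorial, cis to axial CH2OH) | C=C1CC[C@@H]2[C@](C)(CO)[C@H](O)CC[C@@]2(C)[C@@H]1CC#C[C@H]1COC(C)(C)O1 | intermediate
15 | 3,19-O-(di-tert-butylsilylene) derivative of 14 | C=C1CC[C@@H]2[C@]3(C)CO[Si](C(C)(C)C)(C(C)(C)C)O[C@@H]3CC[C@@]2(C)[C@@H]1CC#C[C@H]1COC(C)(C)O1 | intermediate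
16 | (12E)-13-(tributylstannyl)alkene from 15 | C=C1CC[C@@H]2[C@]3(C)CO[Si](C(C)(C)C)(C(C)(C)C)O[C@@H]3CC[C@@]2(C)[C@@H]1C/C=C(/[Sn](CCCC)(CCCC)CCCC)[C@H]1COC(C)(C)O1 | intermediate (not isolated)
17 | (12E)-13-iodoalkene, 14,15-acetonide | C=C1CC[C@@H]2[C@]3(C)CO[Si](C(C)(C)C)(C(C)(C)C)O[C@@H]3CC[C@@]2(C)[C@@H]1C/C=C(/I)[C@H]1COC(C)(C)O1 | intermediate
18 | (12E)-13-iodoalkene (14R)-14,15-diol | C=C1CC[C@@H]2[C@]3(C)CO[Si](C(C)(C)C)(C(C)(C)C)O[C@@H]3CC[C@@]2(C)[C@@H]1C/C=C(/I)[C@H](O)CO | intermediate (not isolated)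
19 | (12E)-13-iodoalkene, 14,15-cyclic methyl orthoacetate (orthoester carbon epimers) | C=C1CC[C@@H]2[C@]3(C)CO[Si](C(C)(C)C)(C(C)(C)C)O[C@@H]3CC[C@@]2(C)[C@@H]1C/C=C(/I)[C@H]1COC(C)(OC)O1 | intermediate
20 | 13-lithioalkene from 19 (geometry retained) | C=C1CC[C@@H]2[C@]3(C)CO[Si](C(C)(C)C)(C(C)(C)C)O[C@@H]3CC[C@@]2(C)[C@@H]1C/C=C(/[Li])[C@H]1COC(C)(OC)O1 | intermediate (not isolated)
21 | lithium (12E)-13-carboxylate bearing the orthoacetate | C=C1CC[C@@H]2[C@]3(C)CO[Si](C(C)(C)C)(C(C)(C)C)O[C@@H]3CC[C@@]2(C)[C@@H]1C/C=C(/C(=O)O[Li])[C@H]1COC(C)(OC)O1 | intermediate (not isolated)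
22 | 3,19-O-(di-tert-butylsilylene)-14-O-acetylandrographolide | C=C1CC[C@@H]2[C@]3(C)CO[Si](C(C)(C)C)(C(C)(C)C)O[C@@H]3CC[C@@]2(C)[C@@H]1C/C=C1/C(=O)OC[C@H]1OC(C)=O | intermediate
23 | 14-O-acetylandrographolide, (3S,4E)-4-{2-[(1R,4aS,5R,6R,8aS)-6-hydroxy-5-(hydroxymethyl)-5,8a-dimethyl-2-methylidenedecahydronaphthalen-1-yl]ethylidene}-5-oxooxolan-3-yl acetate | C=C1CC[C@@H]2[C@](C)(CO)[C@H](O)CC[C@@]2(C)[C@@H]1C/C=C1/C(=O)OC[C@H]1OC(C)=O | target

**Totals.** Total step count: 13. Longest linear sequence: 12 steps (1, 2, 3, 4, 6, 7, 8, 9, 10, 11, 12, 13).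

**Steps most likely to fail**

Step 12. The lithio species may undergo β-elimination toward an allene before it is carboxylated. After carboxylation, the dioxolanylium ion may be captured by adventitious water or by methanol faster than by the carboxylate, which would scramble the acetate between O14 and O15. The fallback sets out from 17 and comes back at 22. Methanolysis of 17 (PPTS, MeOH) would give the iodo diol 18, now isolated. Palladium-catalysed carbonylative lactonisation [PdCl2(PPh3)2, CO (1 atm), Et3N, THF, 50 °C] should then convert it, through an acylpalladium species trapped by the primary C15 hydroxyl, into 3,19-O-(di-tert-butylsilylene)andrographolide F1. Acetylation of the free C14 hydroxyl (Ac2O, pyridine, 0 °C to rt) would give 22.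

Step 7. Facial control by the auxiliary on the non-chelated α-methyl radical may be insufficient or of the wrong sense, so that the series epimeric in the whole decalin is formed alongside the wanted one. The fallback sets out from 7 and comes back at 14. It moves the quaternary centre to a later enolate alkylation and uses a Lewis-acid-chelated radical instead. (1R,2S,5R)-8-Phenylmenthol F2 would be acetoacetylated (2,2,6-trimethyl-4H-1,3-dioxin-4-one, xylene, 140 °C) to (1R,2S,5R)-8-phenylmenthyl 3-oxobutanoate F3. Its dianion (LDA) would be alkylated with 7 to give the α-unsubstituted polyene keto ester F4. Cyclisation with Mn(OAc)3, Cu(OAc)2 and Yb(OTf)3 in CF3CH2OH at 0 °C, through the chelated dicarbonyl radical on the face away from the aryl ring, should give the bicyclic β-keto ester F5. C-Methylation (K2CO3, MeI, acetone) anti to the C20 methyl would place the ester axial and give the methylated keto ester F6. LiAlH4 would then deliver 14.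

Step 3. Oxidation may leak to the doubly activated C11 methylene or the internal olefin, and over-oxidation may erode the yield of the single allylic alcohol. The fallback sets out from 2 (used as its Grignard reagent 4) and comes back at 6. It carries out the allylic oxidation before the alkyne is attached, on a substrate whose allylic acetate deactivates the other olefin. Geranyl acetate F7 would be oxidised (SeO2 cat., t-BuOOH) to (2E,6E)-8-hydroxy-3,7-dimethylocta-2,6-dienyl acetate F8, silylated (TBSCl, imidazole) to the silyl ether acetate F9, and deacetylated (K2CO3, MeOH) to the allylic alcohol F10. The Appel reaction (CBr4, PPh3) would give the allylic bromide F11. Copper-catalysed coupling with 4 would give the silyl-protected enyne F12, and TBAF in THF would release 6.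

**Further compounds**

F1 | step 12 | 3,19-O-(di-tert-butylsilylene)andrographolide | C=C1CC[C@@H]2[C@]3(C)CO[Si](C(C)(C)C)(C(C)(C)C)O[C@@H]3CC[C@@]2(C)[C@@H]1C/C=C1/C(=O)OC[C@H]1O
F2 | step 7 | (1R,2S,5R)-8-phenylmenthol | CC(C)(c1ccccc1)[C@@H]1CC[C@@H](C)C[C@H]1O
F3 | step 7 | (1R,2S,5R)-8-phenylmenthyl 3-oxobutanoate | CC(=O)CC(=O)O[C@@H]1C[C@H](C)CC[C@H]1C(C)(C)c1ccccc1
F4 | step 7 | (1R,2S,5R)-8-phenylmenthyl (6E,10E)-14-[(4S)-2,2-dimethyl-1,3-dioxolan-4-yl]-6,10-dimethyl-3-oxotetradeca-6,10-dien-13-ynoate | O=C(CC(=O)CC/C(C)=C/CC/C(C)=C/CC#C[C@H]1COC(C)(C)O1)O[C@@H]1C[C@H](C)CC[C@H]1C(C)(C)c1ccccc1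
F5 | step 7 | bicyclic β-keto ester without the C4 methyl (C4 epimers, keto and enol forms) | C=C1CC[C@@H]2C(C(=O)O[C@@H]3C[C@H](C)CC[C@H]3C(C)(C)c3ccccc3)C(=O)CC[C@@]2(C)[C@@H]1CC#C[C@H]1COC(C)(C)O1
F6 | step 7 | C4-methylated decalin keto ester, (1R,2S,5R)-8-phenylmenthyl analogue of 13 | C=C1CC[C@@H]2[C@](C)(C(=O)O[C@@H]3C[C@H](C)CC[C@H]3C(C)(C)c3ccccc3)C(=O)CC[C@@]2(C)[C@@H]1CC#C[C@H]1COC(C)(C)O1
F7 | step 3 | geranyl acetate | CC(C)=CCC/C(C)=C/COC(C)=O
F8 | step 3 | (2E,6E)-8-hydroxy-3,7-dimethylocta-2,6-dienyl acetate | OC/C(C)=C/CC/C(C)=C/COC(C)=O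
F9 | step 3 | (2E,6E)-8-(tert-butyldimethylsilyloxy)-3,7-dimethylocta-2,6-dienyl acetate | CC(C)(C)[Si](C)(C)OC/C(C)=C/CC/C(C)=C/COC(C)=O
F10 | step 3 | (2E,6E)-8-(tert-butyldimethylsilyloxy)-3,7-dimethylocta-2,6-dien-1-ol | CC(C)(C)[Si](C)(C)OC/C(C)=C/CC/C(C)=C/CO
F11 | step 3 | (2E,6E)-1-bromo-8-(tert-butyldimethylsilyloxy)-3,7-dimethylocta-2,6-diene | CC(C)(C)[Si](C)(C)OC/C(C)=C/CC/C(C)=C/CBr
F12 | step 3 | tert-butyldimethylsilyl ether of 6 | CC(C)(C)[Si](C)(C)OC/C(C)=C/CC/C(C)=C/CC#C[C@H]1COC(C)(C)O1
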